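At 3.0 d we read one number from this flask: the product standing then. Starting material in the first phase meets reagent passing in from the second phase, while protic impurity turns starting material into quenched substrate.

| flask | starting material | reagent in the second phase | protic impurity | remark | time | volume of the second phase over the first |
|---|---|---|---|---|---|---|
| Friday's | 0.15 M | 1.8 equiv | 0.060 M | run made earlier |  |  |
| Saturday's | 0.22 M | 1.8 equiv | 0.060 M | run made earlier |  |  |
| Thursday's | 0.30 M | 1.8 equiv | 0.030 M | run made earlier |  |  |
| flask | 0.30 M | 1.80 equiv | 0.0600 M |  | 3.0 d | 2.0 |

| run | time / d | product / % |
|---|---|---|
| Friday's | 0.625 | 2.5 |
| Friday's | 1.25 | 4.6 |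
| Friday's | 2.00 | 10.5 |
| Friday's | 3.00 | 12.7 |
| Friday's | 4.00 | 15.4 |
| Saturday's | 0.250 | 0 |
| Saturday's | 0.500 | 3.1 |
| Saturday's | 1.04 | 7.8 |
| Saturday's | 2.08 | 14.9 |
| Saturday's | 4.00 | 24.3 |
| Thursday's | 0.625 | 5.6 |
| Thursday's | 1.25 | 13.3 |
| Thursday's | 2.00 | 21.4 |
| Thursday's | 3.00 | 26.5 |
| Thursday's | 4.00 | 33.7 |

(each reading ± 1 percentage point)

- in the second phase: reagent in the second phase; everything else is in the first
- charges count per volume of the first phase; a concentration in a rate is the amount of a species over the volume of its own phase; every rate counts per litre of the first phase
- the numbers in the tables scatter with a standard deviation of 1 percentage point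
- steps thought possible: starting material + reagent in the reaction phase -> product; starting material + protic impurity -> quenched substrate; reagent in the reaction phase <-> reagent in the second phase; reagent in the reaction phase <-> dormant form
- the earlier runs hold the two phases in the same ratio of volumes as the flask asked about

- beta: doubling the transfer coefficient of the reagent in the second phase, all else as stated
- eta: doubling the amount of reagent in the second phase, all else as stated

- the product standing at 3.0 d, as a percentage of the starting material charged
- the change that raises the amount of product at 3.0 d, in percent of the starting material charged most ("none" if none brings more than 2 percentage points) (beta / eta / none)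
- amount of product at 3.0 d, in percent of the starting material charged, after beta

We carry one quantity, the quench share s, 20.0% here: the charge of protic impurity over the charge of starting material. The impurity is the limiting reagent of the quench, so taking them one to one, s is the largest part of the charge it can remove.

From above: Thursday's run matches this flask except that it holds 0.030 M of impurity, less than the flask's 0.0600 M. Its reading, within a scatter of 1 percentage point, is our upper bound:

upper bound = 26.5% at 3.00 d

From below: we replace the falling curve of starting material by a step at the start, and we take product as proportional to what survives the step, at equal reagent. If Thursday's run lost nothing: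

lower bound = 26.5% × (1 − s) = 21.2%

But Thursday's impurity also took its part of the charge, with its own share s_T = 10.0%. Putting the same step into Thursday's run tightens the lower end, though this is an estimate and no longer a strict bound:

tightened lower estimate = 26.5% × (1 − s) / (1 − s_T) = 23.6%

We commit to the range from 23.6% to 26.5%, both resting on a reading with its scatter.

The forecast gives 24%, inside our bracket, with eta as the best change and 25% after beta. Its ground for the loss: "so the impurity removes nearly its own equivalent of substrate early".

The flask gives 25.4%, also inside the bracket. The best change is eta, gaining 18 points against 0.58 points for beta, which gives 26.0%. At 3.00 d the flask holds 20.0% of quenched substrate, with 0.194% of the impurity's charge left, and s said 20.0%.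

    starting material + reagent in the reaction phase → product (k = 0.0510 L mol⁻¹ h⁻¹)
    starting material + protic impurity → quenched substrate (k = 0.420 L mol⁻¹ h⁻¹)
    reagent in the reaction phase ⇌ reagent in the second phase, rate k3*([reagent in the reaction phase] - [reagent in the second phase]/K3) per volume of the first phase (partition coefficient = 1.70, kL = 0.350 h⁻¹)
    reagent in the reaction phase ⇌ dormant form (K = 0.350, k = 0.0190 h⁻¹)

On the neighbour charged with 0.51 M of starting material, the same impurity gives s = 11.8%. Computed, that neighbour holds 11.8% of quenched substrate at 3.00 d, and 39.6% of product.

The numbers in the tables stem from a simulated flask from invented constants, and the scatter is random.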